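All runs are calculated from invented constants, noise included.

The ash run, charged with more G than the birch run, holds less J early: over its first three readings, summed, ash over birch gives 0.963. Both runs share those times, and if J → E is first order, J falls by the same factor in each, so time drops out of the ratio. What remains is the ratio of the J that escapes G.

| flask | J | G | remark | time |
|---|---|---|---|---|
| birch | 10 mM | 0.34 mM | run made earlier |  |
| ash | 10 mM | 0.75 mM | run made earlier |  |
| elm | 20 mM | 0.50 mM | run made earlier |  |
| flask | 10 mM | 0.500 mM |  | 15 d |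

| run | time / d | D / % | J / % |
|---|---|---|---|
| birch | 0.167 | 9.4 | 62.1 |
| birch | 0.333 | 19.9 | 39.6 |
| birch | 0.625 | 27.9 | 18.4 |
| birch | 1.25 | 22.1 | 3.5 |
| birch | 3.00 | 9.0 | 0 |
| birch | 6.00 | 6.0 | 0.6 |
| birch | 12.0 | 4.3 | 0 |
| ash | 0.167 | 10.1 | 60.4 |
| ash | 0.333 | 21.0 | 37.5 |
| ash | 0.625 | 26.9 | 17.7 |
| ash | 1.25 | 20.5 | 3.3 |
| ash | 3.00 | 9.1 | 0 |
| ash | 6.00 | 6.2 | 0 |
| ash | 12.0 | 3.4 | 0.2 |
| elm | 0.167 | 10.3 | 61.7 |
| elm | 0.500 | 25.7 | 26.7 |
| elm | 1.25 | 21.8 | 3.8 |
| elm | 4.00 | 8.2 | 0.1 |
| elm | 12.0 | 5.6 | 0 |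

(standard deviation of a reading: 0.5 percentage points)

- the best time, 15 d at the latest, for D
- the amount of D, in percent of the J charged, at that time

- what may be going on: E <-> D; J + G -> X; D <-> L; E <-> Q; J -> E

I suppose J + G → X takes one J per G, with G the limiting reagent of that side step. For the flask, u is 95.0%, the usable share: the part of the charged J left once each G has taken one J. The runs have 96.6% (birch) and 92.5% (ash), so the ratio should be 0.958, beside the 0.963 read from the scattered readings. But one pair of readings would be weak, which is why I summed three, and J is not D.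

So I scale the highest D readings, both at 0.625 d. Birch's 27.9% becomes 27.4% and ash's 26.9% becomes 27.6%. These agree within the scatter. The objection is that the true top may fall between readings, and I can't compute that away. I commit to about 27.5% near that time, since D is down to 4.3% at 12.0 d in birch.

The forecast says 27.8% at 0.7 d, holding that “G quickly and stoichiometrically scavenges J”. The flask gives 27.3% at 0.691 d.

    E ⇌ D (K = 2.16, k = 0.00379 min⁻¹)
    J + G → X (k = 3.64 M⁻¹ min⁻¹)
    D ⇌ L (K = 2.50, k = 7.11 × 10⁻⁴ min⁻¹)
    E ⇌ Q (K = 63.3, k = 0.00134 min⁻¹)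
    J → E (k = 0.00184 min⁻¹)

In the flask, G with J held at its charge (pseudo-first-order) has a half-life of 0.0132 d, far shorter than the 0.26 d of J by its conversion into E at 0.261 d, and at 0.691 d G stands at 0% and X at 5.00%, beside the 5.00% of the charge that lies outside u. The same flask with 2.0 mM of G has u of 80.0%, so scaling asks 23.0%, and that flask gives 23.0%.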